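## The problem

Compound 17 is a macrocyclic bis(bibenzyl) with no stereocentre: four benzene rings, lettered A (phenol, OH meta to its benzylic carbon), B (meta-phenylene), C (para-phenylene) and D (phenol, OH para to its benzylic carbon), are joined in the cyclic order A–O–B–CH2CH2–C–O–D–CH2CH2–A, a 20-membered ring. The task is therefore connectivity and ring closure, not configuration: two diaryl ether bonds between rings that carry no electron-withdrawing group, two ethylene bridges, and a macrocyclisation that must outrun oligomerisation. Three phenolic oxygens appear on the way (ring A OH, ring D OH, and the ring B oxygen, which is a phenol until the A–O–B bond exists); the first two sit in almost identical environments and are best distinguished by construction, not by selective protection. Free electron-rich phenols and four benzylic CH2 groups exclude harsh oxidants late in the route. Closing the ring through an aryl–oxygen bond would need a copper- or palladium-mediated coupling of unactivated partners at high dilution. Ring A offers a way round this: C1 bears OH, the adjacent C6 bears the ring B oxygen, and C3, para to C6, bears the bridge, which is the pattern of a 6-aryloxy-3-alkylcyclohex-2-en-1-one with C1 as carbonyl carbon. At that oxidation level C6 is tetrahedral and α to a ketone, so the A–O–B bond can be made by SN2 displacement of an α′-bromide by the ring B phenoxide, and the carbonyl oxygen becomes the ring A hydroxyl on dehydrogenation. The only stereocentre on the way, C6, is formed racemic, inverted in the ring closure and erased on aromatisation, so it controls nothing; the one fragile function is the α′-bromo enone, which loses HBr under base.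

## Retrosynthesis

**17 ⇒ 16 ⇒ 15.** No skeletal bond is cut. The ring D methyl ether of 16 is the last protecting group, and the ring A phenol of 16 is traced back to the cyclohex-2-en-1-one of 15 by adding two hydrogens. Carrying ring A as an enone instead of a protected phenol means its oxygen is a carbonyl until the penultimate step and never has to be told apart from the ring D oxygen. The forward step must dehydrogenate a 6-aryloxy enone without attacking benzylic CH2 groups.

**15 ⇒ 14.** The O(ring B)–C6(ring A) bond is cut. The neighbouring cuts are an aryl–oxygen bond (a macrocyclic Ullmann coupling of unactivated partners) or a CH2–CH2 bridge (olefination then hydrogenation, which the enone would not survive). The chosen cut ends at a tetrahedral, carbonyl-activated carbon. Precursor 14 is acyclic and holds exactly one free phenol and one electrophilic carbon. The forward reaction must make substitution faster than loss of HBr and faster than intermolecular etherification.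

**14 ⇒ 13 ⇒ 11.** The C6–Br bond and the phenol protecting group are removed. A 3-alkylcyclohex-2-enone has a single sp3 α-carbon, C6, so kinetic enolisation places the bromide para to the bridge without any regiochemical choice. The ring B oxygen travels as a methoxymethyl ether: it withstands every base and organometallic used earlier and is cleaved by acid-catalysed transacetalisation. Under those conditions no phenoxide meets the bromide at preparative concentration, as it would with fluoride or base cleavage of a silyl ether or ester.

**11 ⇒ 8 + 9.** The C3(ring A)–CH2 bond is cut. Styrene 8 is hydroborated to borane 10 and coupled with bromo enone 9 in a B-alkyl Suzuki–Miyaura reaction. The neighbouring option, 1,2-addition of a phenethyl Grignard reagent to a 3-alkoxycyclohexenone with acid transposition, would first require the styrene to be converted into alcohol, bromide and organomagnesium. Precursor 8 already has rings B, C and D and all ether oxygens in place. The forward step needs anti-Markovnikov hydroboration and a coupling faster than base hydrolysis of 9.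

**8 ⇒ 7 ⇒ 5 + 6.** The vinyl group comes from aldehyde 7 by Wittig methylenation, and the O–C(ring C) bond is cut to bromide 5 and isovanillin 6 (Ullmann ether synthesis). An SNAr union with a para-fluoro benzaldehyde would form the ether more easily but would give a dialdehyde whose two formyl groups need protection to be told apart. Here 6 brings its single aldehyde exactly where the ring A bridge must grow. The forward step asks a copper catalyst to couple an ortho-methoxy phenol with an unactivated aryl bromide.

**5 ⇒ 2 + 3 (through 4), 2 ⇒ 1.** The aryl(ring B)–CH2 bond is cut. Styrene 3 is hydroborated to 4 and coupled with iodide 2, which is 3-iodophenol 1 after protection. A Wittig–hydrogenation sequence would need a phosphonium salt made in several steps and a hydrogenation that would also remove the bromine required for the ether synthesis. The forward step relies on zerovalent palladium inserting into C–I much faster than into C–Br.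

## Roads not taken

**Alternative 1:** Ring C is cut across two of its C–C bonds in a retro-Diels–Alder sense. The seco compound A2 carries a 2-aryloxybuta-1,3-diene on the ring D oxygen and a terminal ynone on the ring B benzylic carbon. Heating A2 at high dilution and dehydrogenating the cyclohexadiene with DDQ in the same flask would give the macrocyclic aryl benzyl ketone A1, with both phenols as methyl ethers.
- Merits: one operation forms two C–C bonds, ring C and the macrocycle. The "para" preference of a 2-oxygenated diene towards an ynone matches the 1,4-pattern of ring C. No elimination-prone halide is involved, and neither a copper ether synthesis nor a halostyrene is needed for ring C.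
- Weak points: A2 contains a polymerisable, hydrolytically labile dienyl ether and a terminal ynone that is a Michael acceptor. The cycloaddition must pass through a 20-membered transition state under prolonged heating, where the tether may also allow the "meta" orientation. The product keeps a carbonyl that must be removed before demethylation.
- Comparison: the step count after the key step is the same (two). Alternative 1 is better in complexity gained per step. The chosen plan sets against it a precursor (14) assembled from stable catalogue aromatics by routine couplings, and a fast, irreversible SN2 closure at room temperature in place of a slow thermal reaction of two sensitive π-systems.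

**Alternative 2:** The O–C(ring D) bond is cut. Seco compound A4 carries a 2,6-dibromophenol as ring D and a 2,6-dichlorophenol as ring C, with ring A as methyl ether. Tl(NO3)3 in methanol would oxidise the dibromophenol, the ring C phenol oxygen would add at its ortho carbon, and zinc in acetic acid would reduce the bromo dienone to the halogenated macrocycle A3. Hydrodehalogenation and demethylation would follow.
- Merits: a diaryl ether is made directly from two phenols with regiochemistry dictated by the halogens. Ring A is aromatic throughout, so no dehydrogenation is needed, and the ether that the chosen plan makes in a separate copper step is formed in the ring closure itself.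
- Weak points: stoichiometric, highly toxic trivalent thallium; four halogens to install and three to remove afterwards; an oxidation that may also attack the other electron-rich aryl ether rings; and a flexible bibenzyl substrate that offers little preorganisation for the oxidative closure.
- Comparison: Alternative 2 is more direct in forming the C–O–D ether and avoids any carbocycle aromatisation. The chosen plan sets against it the absence of thallium and halogen ballast, and a ring closure whose site is fixed by one phenol and one sp3 electrophile.

**Alternative 3:** The B–C bridge is cut on both sides of a one-carbon linchpin. Seco compound A6 carries a benzylic chloride on ring C and a boronate on ring B (taken as the pinacol ester). Under CO, the zerovalent palladium complex Pd(PPh3)4 with K2CO3 would insert into the benzylic C–Cl bond, take up CO and couple with the boronate to give the macrocyclic ketone A5. Carbonyl removal and double demethylation would follow.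
- Merits: the precursor is fully aromatic and shelf-stable, and the closure is catalytic and forms C–C bonds far from the oxygen functions. In robustness of the precursor it is superior to the bromo enone 14.
- Weak points: at the dilution a macrocyclisation needs, CO insertion must still beat direct benzyl–aryl coupling, which would give a ring-contracted diarylmethane. Benzylpalladium species also homocouple. The extra carbonyl costs a deoxygenation, and both phenolic oxygens (rings A and D) would be carried as identical methyl ethers through a longer fragment synthesis.
- Comparison: the chosen plan sets against it a two-component closure with no gas uptake, no redundant carbonyl, and a ring A oxygen pattern that arises from the enone by itself.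

Key step: step 8

Assumption: 13, 14 and 15 are racemates drawn as one enantiomer (the target has no stereocentre), and 1, 3, 6 and 9 are treated as catalogue chemicals.

## Route

Step 1
Reactants: 1 3-iodophenol
Product: 2 1-iodo-3-(methoxymethoxy)benzene
Conditions: NaH, THF/DMF, 0 °C; MOMCl, 0 °C → rt
Reagents that add atoms: chloromethyl methyl ether, COCCl
Why: Williamson-type O-alkylation of the sodium phenoxide by the highly reactive α-chloro ether; the resulting acetal is inert to the bases, boranes and organometallics of steps 2–6 and is removed later under mild acid.

Step 2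
Reactants: 3 4-bromostyrene (1-bromo-4-ethenylbenzene); 2 1-iodo-3-(methoxymethoxy)benzene
Product: 5 1-bromo-4-{2-[3-(methoxymethoxy)phenyl]ethyl}benzene, via B-alkyl-9-BBN adduct 4 (not isolated)
Conditions: 9-BBN, THF, 0 °C → rt; then 2, PdCl2(dppf) (3 mol%), aq K3PO4, DMF, rt
Reagents that add atoms: 9-borabicyclo[3.3.1]nonane, B1C2CCCC1CCC2 (boron and its carbons stay only in the intermediate 4; 5 keeps one hydrogen of it)
Why: Anti-Markovnikov hydroboration of the styrene followed by B-alkyl Suzuki–Miyaura coupling; zerovalent palladium inserts into the C–I bond of 2 far faster than into the C–Br bond of 4 or 5 at room temperature, so the bromide survives for step 3 and the bibenzyl bridge is formed directly at the saturated level.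

Step 3
Reactants: 5 1-bromo-4-{2-[3-(methoxymethoxy)phenyl]ethyl}benzene; 6 isovanillin (3-hydroxy-4-methoxybenzaldehyde)
Product: 7 4-methoxy-3-(4-{2-[3-(methoxymethoxy)phenyl]ethyl}phenoxy)benzaldehyde
Conditions: CuI (10 mol%), Me2NCH2CO2H·HCl (30 mol%), Cs2CO3, 1,4-dioxane, 100 °C
Reagents that add atoms: none
Why: Ullmann diaryl ether synthesis with an amino-acid ligand; the phenoxide of 6 (aldehyde meta to the oxygen, so still nucleophilic) binds monovalent copper, which inserts into the aryl bromide and reductively eliminates the ether, while the non-enolisable aldehyde and the acetal tolerate carbonate.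

Step 4
Reactants: 7 4-methoxy-3-(4-{2-[3-(methoxymethoxy)phenyl]ethyl}phenoxy)benzaldehyde
Product: 8 4-ethenyl-1-methoxy-2-(4-{2-[3-(methoxymethoxy)phenyl]ethyl}phenoxy)benzene
Conditions: Ph3PCH3Br, KOtBu, THF, 0 °C → rt
Reagents that add atoms: methyltriphenylphosphonium bromide, C[P+](c1ccccc1)(c1ccccc1)c1ccccc1.[Br-]
Why: Wittig methylenation of a non-enolisable aryl aldehyde with the unstabilised ylide; no other electrophile is present.

Step 5
Reactants: 8 4-ethenyl-1-methoxy-2-(4-{2-[3-(methoxymethoxy)phenyl]ethyl}phenoxy)benzene; 9 3-bromocyclohex-2-en-1-one
Product: 11 3-{2-[4-methoxy-3-(4-{2-[3-(methoxymethoxy)phenyl]ethyl}phenoxy)phenyl]ethyl}cyclohex-2-en-1-one, via B-alkyl-9-BBN adduct 10 (not isolated)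
Conditions: 9-BBN, THF, 0 °C → rt; aq K3PO4; then 9, PdCl2(dppf) (5 mol%), DMF, rt → 40 °C
Reagents that add atoms: 9-borabicyclo[3.3.1]nonane, B1C2CCCC1CCC2 (boron and its carbons stay only in the intermediate 10; 11 keeps one hydrogen of it)
Why: Hydroboration and B-alkyl Suzuki–Miyaura coupling with a β-bromo enone, a vinylogous acyl bromide that undergoes oxidative addition to zerovalent palladium readily; adding the aqueous base before 9 destroys residual B–H so that the enone carbonyl is not reduced.

Step 6
Reactants: 11 3-{2-[4-methoxy-3-(4-{2-[3-(methoxymethoxy)phenyl]ethyl}phenoxy)phenyl]ethyl}cyclohex-2-en-1-one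
Product: 13 (±)-6-bromo-3-{2-[4-methoxy-3-(4-{2-[3-(methoxymethoxy)phenyl]ethyl}phenoxy)phenyl]ethyl}cyclohex-2-en-1-one, via silyl dienol ether 12 (not isolated)
Conditions: LDA, THF, −78 °C; TMSCl; then NBS, THF, −78 → 0 °C
Reagents that add atoms: N-bromosuccinimide, O=C1CCC(=O)N1Br (bromine of 13); chlorotrimethylsilane, C[Si](C)(C)Cl (silyl group of the intermediate 12 only)
Why: Kinetic deprotonation occurs at C6, the only sp3 α-carbon, giving the cross-conjugated dienolate, which is trapped as the 2-silyloxy diene and brominated at its nucleophilic terminus (α′-bromination of an enone through its silyl dienol ether); the new C6 centre is formed racemic with no controlling element and none is needed, and at −78 °C the aryl ethers are far less nucleophilic than the dienol ether.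

Step 7
Reactants: 13 (±)-6-bromo-3-{2-[4-methoxy-3-(4-{2-[3-(methoxymethoxy)phenyl]ethyl}phenoxy)phenyl]ethyl}cyclohex-2-en-1-one
Product: 14 (±)-6-bromo-3-{2-[3-(4-{2-(3-hydroxyphenyl)ethyl}phenoxy)-4-methoxyphenyl]ethyl}cyclohex-2-en-1-one
Conditions: TsOH·H2O (cat.), MeOH/CH2Cl2, 35 °C; neutral work-up
Reagents that add atoms: none
Why: Acid-catalysed transacetalisation of the aryl methoxymethyl ether to methanol; no base is present, so the bromo enone cannot lose HBr or be attacked by phenoxide, and the sulfonate counter-ion avoids halide exchange at C6.

Step 8
Reactants: 14 (±)-6-bromo-3-{2-[3-(4-{2-(3-hydroxyphenyl)ethyl}phenoxy)-4-methoxyphenyl]ethyl}cyclohex-2-en-1-one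
Product: 15 (±)-macrocyclic enone in which ring A is a cyclohex-2-en-1-one bearing the CH2CH2 bridge to ring D at C3 and the ring B oxygen at C6, with ring D as methyl ether
Conditions: Cs2CO3 (3 equiv), DMF, 25 °C, Ar, syringe-pump addition of 14 over 12 h to a final concentration of about 0.002 M
Reagents that add atoms: none
Why: Cs2CO3 deprotonates only the ring B phenol of 14, and the cesium phenoxide attacks C6 from the face opposite to bromide in an SN2 displacement whose transition state is stabilised by overlap with the adjacent carbonyl π* orbital. The closest known reaction type is the Williamson O-alkylation of phenoxides by α-bromo ketones (as in 2-aryloxycyclohexanones from 2-bromocyclohexanone) and its macrocyclic cesium carbonate/high-dilution version. The 20-membered ring closes end to end in the exo-tet mode at a tetrahedral carbon, and the two flexible CH2CH2 bridges keep strain low. C6 is inverted, but 14 is racemic, so 15 is racemic and no element has to control this centre, which disappears in step 9. Ring closure must beat oligomerisation, which slow addition into a dilute carbonate suspension secures. Substitution must beat loss of HBr, which would aromatise ring A without its ether oxygen: the phenoxide is a weak base and a good nucleophile, the C–Br bond is activated by the carbonyl, and carbonate at 25 °C hardly enolises the enone. O- over C-alkylation is favoured by the loosely paired cesium phenoxide in DMF, and the ring D oxygen, being a methyl ether, cannot compete.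

Step 9
Reactants: 15 (±)-macrocyclic enone
Product: 16 macrocyclic phenol with ring A aromatic (free OH) and ring D as methyl ether
Conditions: Pd(O2CCF3)2 (5 mol%), 2-(dimethylamino)pyridine (10 mol%), TsOH (20 mol%), O2 (1 atm), DMSO, 80 °C
Reagents that add atoms: none
Why: Palladium-catalysed aerobic dehydrogenation of a cyclohexenone to a phenol: a divalent palladium enolate undergoes β-hydride elimination to a dienone that tautomerises to the arene, and O2 reoxidises zerovalent palladium; unlike quinone oxidants, this catalyst leaves the electron-rich benzylic CH2 groups alone.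

Step 10
Reactants: 16 macrocyclic phenol with ring D as methyl ether
Product: 17 target macrocycle (CNP0329842.0), both phenols free
Conditions: BBr3, CH2Cl2, −78 → 0 °C; then H2O
Reagents that add atoms: none
Why: Lewis-acid ether cleavage: boron coordinates the methoxy oxygen and bromide attacks the methyl carbon by SN2, while the diaryl ether C–O bonds at sp2 carbon are not cleaved; hydrolysis of the aryl borates frees both phenols.

## Compound list

1 | 3-iodophenol | Oc1cccc(I)c1 | starting material
2 | 1-iodo-3-(methoxymethoxy)benzene | COCOc1cccc(I)c1 | intermediate
3 | 4-bromostyrene (1-bromo-4-ethenylbenzene) | C=Cc1ccc(Br)cc1 | starting material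
4 | 9-[2-(4-bromophenyl)ethyl]-9-borabicyclo[3.3.1]nonane | Brc1ccc(CCB2C3CCCC2CCC3)cc1 | intermediate (not isolated)
5 | 1-bromo-4-{2-[3-(methoxymethoxy)phenyl]ethyl}benzene | COCOc1cccc(CCc2ccc(Br)cc2)c1 | intermediate
6 | isovanillin (3-hydroxy-4-methoxybenzaldehyde) | COc1ccc(C=O)cc1O | starting material
7 | 4-methoxy-3-(4-{2-[3-(methoxymethoxy)phenyl]ethyl}phenoxy)benzaldehyde | COCOc1cccc(CCc2ccc(Oc3cc(C=O)ccc3OC)cc2)c1 | intermediate
8 | 4-ethenyl-1-methoxy-2-(4-{2-[3-(methoxymethoxy)phenyl]ethyl}phenoxy)benzene | COCOc1cccc(CCc2ccc(Oc3cc(C=C)ccc3OC)cc2)c1 | intermediate
9 | 3-bromocyclohex-2-en-1-one | O=C1C=C(Br)CCC1 | starting material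
10 | 9-{2-[4-methoxy-3-(4-{2-[3-(methoxymethoxy)phenyl]ethyl}phenoxy)phenyl]ethyl}-9-borabicyclo[3.3.1]nonane | COCOc1cccc(CCc2ccc(Oc3cc(CCB4C5CCCC4CCC5)ccc3OC)cc2)c1 | intermediate (not isolated)
11 | 3-{2-[4-methoxy-3-(4-{2-[3-(methoxymethoxy)phenyl]ethyl}phenoxy)phenyl]ethyl}cyclohex-2-en-1-one | O=C1C=C(CCc2ccc(OC)c(Oc3ccc(CCc4cccc(OCOC)c4)cc3)c2)CCC1 | intermediate
12 | 4-{2-[4-methoxy-3-(4-{2-[3-(methoxymethoxy)phenyl]ethyl}phenoxy)phenyl]ethyl}-2-(trimethylsilyloxy)cyclohexa-1,3-diene | C[Si](C)(C)OC1=CCCC(CCc2ccc(OC)c(Oc3ccc(CCc4cccc(OCOC)c4)cc3)c2)=C1 | intermediate (not isolated)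
13 | (±)-6-bromo-3-{2-[4-methoxy-3-(4-{2-[3-(methoxymethoxy)phenyl]ethyl}phenoxy)phenyl]ethyl}cyclohex-2-en-1-one (racemate, 6R enantiomer drawn) | O=C1C=C(CCc2ccc(OC)c(Oc3ccc(CCc4cccc(OCOC)c4)cc3)c2)CC[C@H]1Br | intermediate
14 | (±)-6-bromo-3-{2-[3-(4-{2-(3-hydroxyphenyl)ethyl}phenoxy)-4-methoxyphenyl]ethyl}cyclohex-2-en-1-one (racemate, 6R enantiomer drawn) | O=C1C=C(CCc2ccc(OC)c(Oc3ccc(CCc4cccc(O)c4)cc3)c2)CC[C@H]1Br | intermediate
15 | (±)-macrocyclic 6-aryloxycyclohex-2-en-1-one: ring A as enone with C3 bound to the CH2CH2 bridge to ring D and C6 bound to the ring B oxygen, ring D as methyl ether (racemate, S enantiomer drawn) | O=C1C=C2CC[C@@H]1Oc1cccc(c1)CCc1ccc(cc1)Oc1cc(ccc1OC)CC2 | intermediate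
16 | ring D mono-O-methyl ether of the target (ring A phenol free) | Oc1cc2ccc1Oc1cccc(c1)CCc1ccc(cc1)Oc1cc(ccc1OC)CC2 | intermediate
17 | target macrocyclic bis(bibenzyl) diphenol, CNP0329842.0 (no stereocentre) | Oc1cc2ccc1Oc1cccc(c1)CCc1ccc(cc1)Oc1cc(ccc1O)CC2 | target

## Step count and least certain steps

Total step count: 10. Longest linear sequence: 10 steps (1 → 17; 3, 6 and 9 enter as purchased partners).

**Step 8 (key step).** The most likely failure is base-induced loss of HBr from the bromo enone, which aromatises ring A irreversibly without its ether oxygen. Intermolecular etherification is the second risk if the stationary concentration of phenoxide rises. Both stem from a secondary, enolisable electrophile meeting a base. Fallback: setting out from 11, the silyl dienol ether 12 would be generated as in step 6 and oxidised with mCPBA (Rubottom oxidation) to the α′-hydroxy enone F1. TsOH in methanol would remove the acetal to give the hydroxy phenol F2. A Mitsunobu etherification (PPh3, DIAD, toluene, high dilution) would then close the same O–C6 bond with inversion under non-basic conditions and return to the route at 15.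

**Step 6.** Bromination may run past the mono stage or reach the electron-rich aryl ether rings, and the product may lose HBr during isolation, because the α′-bromo enone is both activated and acid/base labile. Fallback: again from 11 through 12, hydroxy(tosyloxy)iodobenzene, PhI(OH)OTs, would give the more robust α′-tosyloxy enone F3 with no electrophilic bromine in the flask. Acid methanolysis would give the tosyloxy phenol F4, and the Cs2CO3/high-dilution closure would displace tosylate to rejoin the route at 15.

**Step 7.** Acetal cleavage may be too slow under conditions mild enough for the bromide, or the bromo enone may degrade on prolonged exposure to acidic methanol (solvolysis at C6). Fallback: the order of events would be reversed. From 11, TsOH/MeOH would give the phenol enone F5. LDA (2.2 equiv) and TMSCl would silylate phenoxide and dienolate together to the bis-silyl compound F6 (not isolated). NBS would brominate the dienol ether, and a dilute acid work-up would strip the labile aryl silyl ether to return to the route at 14.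

**Step 9.** Dehydrogenation may stall because palladation has to occur next to a tertiary, aryloxy-substituted α′-carbon. Under the acidic conditions the ring B aryloxide may also be expelled, which would reopen the macrocycle while aromatising ring A. Fallback: from 15, LDA and TMSCl would give the macrocyclic silyl dienol ether F7. Stoichiometric Pd(OAc)2 in MeCN (Saegusa–Ito oxidation) would dehydrogenate it without added acid, and the resulting dienone would tautomerise to rejoin the route at 16.

**Step 5.** Aqueous base may hydrolyse the β-bromo enone by addition–elimination faster than the alkylborane transmetalates, or the alkylpalladium intermediate may undergo β-hydride elimination back to the styrene. Fallback: from 8, the borane 10 would be oxidised (NaOH, H2O2) to the primary alcohol F8 and converted by an Appel reaction (CBr4, PPh3) into the bromide F9. Magnesium would give the Grignard reagent F10 (not isolated), which would add 1,2 to purchased 3-ethoxycyclohex-2-en-1-one (CCOC1=CC(=O)CCC1) to give the carbinol F11 (as its bromomagnesium alkoxide, not isolated). Brief treatment with dilute HCl at 0 °C (Stork–Danheiser transposition) would return to the route at 11.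

## Further compounds

F1 | step 8 | (±)-6-hydroxy-3-{2-[4-methoxy-3-(4-{2-[3-(methoxymethoxy)phenyl]ethyl}phenoxy)phenyl]ethyl}cyclohex-2-en-1-one (racemate, one enantiomer drawn) | O=C1C=C(CCc2ccc(OC)c(Oc3ccc(CCc4cccc(OCOC)c4)cc3)c2)CC[C@H]1O
F2 | step 8 | (±)-6-hydroxy-3-{2-[3-(4-{2-(3-hydroxyphenyl)ethyl}phenoxy)-4-methoxyphenyl]ethyl}cyclohex-2-en-1-one (racemate, one enantiomer drawn) | O=C1C=C(CCc2ccc(OC)c(Oc3ccc(CCc4cccc(O)c4)cc3)c2)CC[C@H]1O
F3 | step 6 | (±)-4-{2-[4-methoxy-3-(4-{2-[3-(methoxymethoxy)phenyl]ethyl}phenoxy)phenyl]ethyl}-2-oxocyclohex-3-en-1-yl 4-methylbenzenesulfonate (racemate, one enantiomer drawn) | O=C1C=C(CCc2ccc(OC)c(Oc3ccc(CCc4cccc(OCOC)c4)cc3)c2)CC[C@H]1OS(=O)(=O)c1ccc(C)cc1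
F4 | step 6 | (±)-4-{2-[3-(4-{2-(3-hydroxyphenyl)ethyl}phenoxy)-4-methoxyphenyl]ethyl}-2-oxocyclohex-3-en-1-yl 4-methylbenzenesulfonate (racemate, one enantiomer drawn) | O=C1C=C(CCc2ccc(OC)c(Oc3ccc(CCc4cccc(O)c4)cc3)c2)CC[C@H]1OS(=O)(=O)c1ccc(C)cc1
F5 | step 7 | 3-{2-[3-(4-{2-(3-hydroxyphenyl)ethyl}phenoxy)-4-methoxyphenyl]ethyl}cyclohex-2-en-1-one | O=C1C=C(CCc2ccc(OC)c(Oc3ccc(CCc4cccc(O)c4)cc3)c2)CCC1
F6 | step 7 | 4-{2-[4-methoxy-3-(4-{2-[3-(trimethylsilyloxy)phenyl]ethyl}phenoxy)phenyl]ethyl}-2-(trimethylsilyloxy)cyclohexa-1,3-diene | C[Si](C)(C)OC1=CCCC(CCc2ccc(OC)c(Oc3ccc(CCc4cccc(O[Si](C)(C)C)c4)cc3)c2)=C1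
F7 | step 9 | trimethylsilyl dienol ether of 15 (ring A as 1-aryloxy-2-silyloxycyclohexa-1,3-diene) | C[Si](C)(C)OC1=C2CCC(=C1)CCc1ccc(OC)c(c1)Oc1ccc(cc1)CCc1cccc(c1)O2
F8 | step 5 | 2-[4-methoxy-3-(4-{2-[3-(methoxymethoxy)phenyl]ethyl}phenoxy)phenyl]ethan-1-ol | OCCc1ccc(OC)c(Oc2ccc(CCc3cccc(OCOC)c3)cc2)c1
F9 | step 5 | 4-(2-bromoethyl)-1-methoxy-2-(4-{2-[3-(methoxymethoxy)phenyl]ethyl}phenoxy)benzene | BrCCc1ccc(OC)c(Oc2ccc(CCc3cccc(OCOC)c3)cc2)c1
F10 | step 5 | {2-[4-methoxy-3-(4-{2-[3-(methoxymethoxy)phenyl]ethyl}phenoxy)phenyl]ethyl}magnesium bromide | Br[Mg]CCc1ccc(OC)c(Oc2ccc(CCc3cccc(OCOC)c3)cc2)c1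
F11 | step 5 | (±)-3-ethoxy-1-{2-[4-methoxy-3-(4-{2-[3-(methoxymethoxy)phenyl]ethyl}phenoxy)phenyl]ethyl}cyclohex-2-en-1-ol (racemate, one enantiomer drawn; bromomagnesium alkoxide in the flask) | CCOC1=C[C@@](O)(CCc2ccc(OC)c(Oc3ccc(CCc4cccc(OCOC)c4)cc3)c2)CCC1
A1 | alternative 1 | macrocyclic aryl benzyl ketone with the carbonyl on ring C, di-O-methyl | COc1ccc2cc1Oc1ccc(cc1)C(=O)Cc1cccc(c1)Oc1ccc(CC2)cc1OC
A2 | alternative 1 | seco diene–ynone: 2-aryloxybuta-1,3-diene on the ring D oxygen, terminal ynone on the ring B benzylic carbon | C=CC(=C)Oc1cc(CCc2ccc(Oc3cccc(CC(=O)C#C)c3)c(OC)c2)ccc1OC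
A3 | alternative 2 | halogenated macrocycle (ring D bromophenol, ring C dichloro, ring A methyl ether) | Oc1c(Br)cc2cc1Oc1c(Cl)cc(cc1Cl)CCc1cccc(c1)Oc1ccc(CC2)cc1OC
A4 | alternative 2 | seco bis-phenol (ring D 2,6-dibromophenol, ring C 2,6-dichlorophenol, ring A methyl ether) | Oc1c(Br)cc(CCc2ccc(Oc3cccc(CCc4cc(Cl)c(O)c(Cl)c4)c3)c(OC)c2)cc1Br
A5 | alternative 3 | macrocyclic aryl benzyl ketone with the carbonyl on ring B, di-O-methyl | COc1ccc2cc1Oc1ccc(cc1)CC(=O)c1cccc(c1)Oc1ccc(CC2)cc1OC
A6 | alternative 3 | seco benzylic chloride (ring C) with pinacol boronate (ring B), di-O-methyl | ClCc1ccc(Oc2cc(CCc3ccc(Oc4cccc(B5OC(C)(C)C(C)(C)O5)c4)c(OC)c3)ccc2OC)cc1
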